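Readings and results are simulated with made-up constants; scatter was added.

At 4.00 h, beta holds 34.3% target and theta 33.2%, although theta was charged with ten times as much protic impurity. The two flasks look nearly the same, and the question is what that impurity costs.

in all of them: starting material 0.13 M (fed, over 2.0 h)
- beta: protic impurity 0.0025 M; run made earlier
- theta: protic impurity 0.027 M; run made earlier
- Monday's: protic impurity 0.00400 M; time 4.0 h
- Tuesday's: protic impurity 0.0120 M; time 4.0 h
- Sunday's: protic impurity 0.0400 M; time 4.0 h

- beta (time / h: target / %, starting material / %): 0.200: 0, 8.4; 0.667: 3.3, 27.1; 1.00: 3.2, 36.3; 1.50: 9.5, 47.3; 2.50: 22.1, 44.4; 3.00: 30.1, 35.3; 4.00: 34.3, 26.3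
- theta (time / h: target / %, starting material / %): 0.200: 0, 9.8; 0.667: 2.1, 26.1; 1.00: 3.6, 32.5; 1.50: 8.3, 42.5; 2.50: 20.2, 37.1; 3.00: 24.9, 28.8; 4.00: 33.2, 20.2

(standard deviation of a reading: 1 percentage point)

- what was read earlier has a scatter of 1 percentage point, one standard deviation
- "hardly changes" means that all values lie within two and a half points (for a concentration: within two and a half percent of the largest)
- percentages count the whole charge, also what has not yet gone in

* amount of target at the end, in percent of the starting material charged for Monday's, Tuesday's, Sunday's, in this order
* the shape of the row from first to last (falls, then rises / falls all the way / rises, then falls / rises all the way / hardly changes)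

The cost shows in starting material and target read together. Averaged over the readings after the feed, this seen pool stands at 64.2% in beta and 54.8% in theta, so theta's pool is smaller, by a relative 14.6%. Theta's extra impurity amounts to 18.8% of the charge of starting material. Suppose that one impurity molecule removes one molecule of starting material, and that the survivors divide among their forms as they do in beta. The first share divided by the second then gives φ, an estimate from scattered readings of the conversion of the impurity in these late hours, 0.775. Time has dropped out of this ratio.

Let a be the impurity charge over the charge of starting material. Target per surviving charge, s, is the target reading divided by (1 − φa). This gives 34.8% for beta and 39.6% for theta. Those two stand 4.8 percentage points apart against a scatter of 1 point per reading; this reckoning takes them as two readings of one share and carries their mean, 37.2%. My own reckoning, s(1 − φa), gives 36.3%, 34.5% and 28.3%, a row that falls throughout.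

The forecast gave 35%, 36% and 30%, with the shape rises, then falls, and called this “a tentative inference”.

The flasks give 36.3%, 34.5% and 28.8%, so the row falls all the way.

    starting material + protic impurity → quenched substrate (k = 13.0 L mol⁻¹ h⁻¹)
    isomer of the product ⇌ starting material (k = 0.300 h⁻¹)
    target ⇌ isomer of the product (K = 0.780, k = 0.530 h⁻¹)
    starting material ⇌ target (K = 2.60, k = 0.0980 h⁻¹)

Carried to Sunday's flask, φ takes 23.8% of the charge out, and Sunday's flask holds 26.1% quenched substrate at 4.00 h. Carried to Monday's flask, φ takes 2.38%, and Monday's flask holds 2.80%. Sunday's target ends below Monday's in part because protic impurity turns starting material into quenched substrate, the largest single effect on that fall. With that step taken away, the fall of 7.5 points from Monday's to Sunday's becomes 0 points.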